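**Plan**

- Numbering: ring A is C1 (carrying the CH2OH carbon C8), C2 (H), C3 (OH), C4 (OH), C5 (Br), C6; C7 is the methylene between C6 and ring B (the 3-bromo-4,5-dihydroxyphenyl ring).
- Enabling feature: C8 and C7 sit on neighbouring ring carbons (C1, C6), so a single ether oxygen C8–O–C7 can link a furan to a 1-bromoalkyne. The furan carbons become C1–C4, the furan oxygen becomes the C4 hydroxyl and its methoxy group the C3 oxygen; the alkyne carbons become C5 (with Br) and C6.
- Retrosynthesis: cut the three O–CH3 bonds and one O–acetyl bond; replace C7–H by a C7–O–C8 ether (a 1,3-dihydroisobenzofuran); cut C1–C6 and C4–C5 of ring A (furan/bromoalkyne Diels–Alder); cut O–C7 (Williamson) and C7–C≡C (Grignard addition to the ring B aldehyde).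
- Forward: ring B is bought; a furan alcohol (2 steps) and a benzylic propargylic dibromide (3 steps) are joined as an ether; ring A and the dihydrofuran ring form together in step 7; the dihydrofuran is then opened reductively at C7–O and the phenols are freed.
- Stereochemistry: the target is achiral; C7 is a racemic stereocentre from step 3 to step 8 and becomes CH2 in step 9.

Key step: step 7

Remark on the chemistry: the C4 hydroxyl delivered by the key step is acetylated before the reductive ring opening, because a free hydroxyl para to C8 would let the C8–O bond ionise and be reduced as well; this costs one extra step.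

**Route**

Step 1
Reactants: 1 methyl 4-bromofuran-2-carboxylate
Product: 2 methyl 4-methoxyfuran-2-carboxylate
Conditions: CuI (10 mol %), 3,4,7,8-tetramethyl-1,10-phenanthroline (20 mol %), Cs2CO3, MeOH, PhMe, 4 Å MS, 110 °C, sealed tube
Reagents that add atoms: methanol, CO
Why: Ullmann-type C–O coupling of a heteroaryl bromide with methanol, in which the phenanthroline-ligated monovalent copper catalyst activates the C–Br bond and the methyl ester is unchanged by methoxide exchange.

Step 2
Reactants: 2 methyl 4-methoxyfuran-2-carboxylate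
Product: 3 (4-methoxyfuran-2-yl)methanol
Conditions: i-Bu2AlH (2.5 equiv), CH2Cl2, −78 → 0 °C; aq. potassium sodium tartrate
Reagents that add atoms: none
Why: Hydride reduction of an ester to the primary alcohol, with a non-acidic tartrate work-up that spares the acid-sensitive 3-alkoxyfuran.

Step 3
Reactants: 4 3-bromo-4,5-dimethoxybenzaldehyde; 5 ethynylmagnesium bromide
Product: 6 1-(3-bromo-4,5-dimethoxyphenyl)prop-2-yn-1-ol (racemic)
Conditions: THF, 0 °C; aq. NH4Cl
Reagents that add atoms: none
Why: Grignard 1,2-addition of an alkynyl nucleophile to an aromatic aldehyde; the aryl bromide does not exchange with an acetylide, and the new C7 stereocentre forms racemic, which is all that is needed.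

Step 4
Reactants: 6 1-(3-bromo-4,5-dimethoxyphenyl)prop-2-yn-1-ol
Product: 7 3-bromo-1-(3-bromo-4,5-dimethoxyphenyl)prop-2-yn-1-ol (racemic)
Conditions: NBS (1.1 equiv), AgNO3 (10 mol %), acetone, 23 °C, dark
Reagents that add atoms: N-bromosuccinimide, O=C1CCC(=O)N1Br
Why: Silver-catalysed bromination of a terminal alkyne through the silver acetylide, placed before the furan enters because NBS would attack the electron-rich 3-alkoxyfuran.

Step 5
Reactants: 7 3-bromo-1-(3-bromo-4,5-dimethoxyphenyl)prop-2-yn-1-ol
Product: 8 1-bromo-5-(1,3-dibromoprop-2-yn-1-yl)-2,3-dimethoxybenzene (racemic)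
Conditions: PBr3 (0.4 equiv), pyridine (cat.), Et2O, 0 °C; used crude
Reagents that add atoms: phosphorus tribromide, BrP(Br)Br
Why: Substitution of an activated secondary alcohol by bromide through its phosphite ester (PBr3 bromination), with no phosphine present that could attack the bromoalkyne.

Step 6
Reactants: 3 (4-methoxyfuran-2-yl)methanol; 8 1-bromo-5-(1,3-dibromoprop-2-yn-1-yl)-2,3-dimethoxybenzene
Product: 10 2-({[3-bromo-1-(3-bromo-4,5-dimethoxyphenyl)prop-2-yn-1-yl]oxy}methyl)-4-methoxyfuran (racemic), via sodium (4-methoxyfuran-2-yl)methanolate 9 (not isolated)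
Conditions: 3, NaH (1.05 equiv), THF, 0 °C; then 8 (1.1 equiv), 0 → 23 °C
Reagents that add atoms: sodium hydride, [Na+].[H-] (sodium of intermediate 9 only)
Why: Williamson ether synthesis in which the primary alkoxide displaces a benzylic propargylic bromide that has no β-hydrogen, as alkoxides are alkylated by 1,3-dibromopropyne at the sp3 carbon with the bromoalkyne untouched; keeping the furan as the nucleophile avoids a self-alkylating furfuryl halide.

Step 7
Reactants: 10 2-({[3-bromo-1-(3-bromo-4,5-dimethoxyphenyl)prop-2-yn-1-yl]oxy}methyl)-4-methoxyfuran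
Product: 12 7-bromo-1-(3-bromo-4,5-dimethoxyphenyl)-5-methoxy-1,3-dihydroisobenzofuran-6-ol (racemic), via oxanorbornadiene cycloadduct 11 (not isolated)
Conditions: PhMe (0.02 M), 2,6-di-tert-butyl-4-methylphenol (cat.), 110–130 °C, sealed tube, argon
Reagents that add atoms: none
Why: On heating, the 4-methoxyfuran (diene, C1–C4) and the tethered 1-bromoalkyne (dienophile, C5≡C6) should undergo an intramolecular [4+2] cycloaddition that forms C1–C6 and C4–C5 and gives oxanorbornadiene 11; lone-pair donation from the C3 methoxy group then breaks the C1–O bridge bond, and loss of the C4 proton aromatises ring A to the C4 phenol. The closest known reaction type is the intramolecular Diels–Alder reaction of furfuryl propargyl ethers followed by opening of the 7-oxanorbornadiene to a 1,3-dihydroisobenzofuran phenol; the bromine on the alkyne is a spectator that ends on C5. The five-membered dihydrofuran ring closes through the C1–C6 bond, an exo closure across the three-atom CH2–O–CH tether, and the six-membered ring A closes through the C4–C5 bond as the cycloadduct ring. No new stereocentre remains, since the two bridgehead centres of 11 become sp2 carbons and C7 stays racemic. The step needs control of the regiochemistry of addition and of bridge opening: the short tether allows only the fused orientation, so the brominated carbon must bond to the unsubstituted furan α-carbon (C4), and the C3 methoxy group is conjugated with a cation at C1 but not at C4, so the oxygen stays on C4 next to the bromine. The electron-rich 3-alkoxyfuran diene and the aryl group on the tether, which favours the reactive rotamer, are what should let the unactivated bromoalkyne react at this temperature.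

Step 8
Reactants: 12 7-bromo-1-(3-bromo-4,5-dimethoxyphenyl)-5-methoxy-1,3-dihydroisobenzofuran-6-ol
Product: 13 7-bromo-1-(3-bromo-4,5-dimethoxyphenyl)-5-methoxy-1,3-dihydroisobenzofuran-6-yl acetate (racemic)
Conditions: Ac2O, pyridine, DMAP (cat.), CH2Cl2, 23 °C
Reagents that add atoms: acetic anhydride, CC(=O)OC(C)=O
Why: DMAP-catalysed O-acylation of the phenol, which lowers the donor strength of the C4 oxygen so that the C8 benzylic position para to it cannot ionise in the next step.

Step 9
Reactants: 13 7-bromo-1-(3-bromo-4,5-dimethoxyphenyl)-5-methoxy-1,3-dihydroisobenzofuran-6-yl acetate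
Product: 14 2-bromo-3-[(3-bromo-4,5-dimethoxyphenyl)methyl]-4-(hydroxymethyl)-6-methoxyphenyl acetate
Conditions: Et3SiH (3 equiv), BF3·OEt2 (2.5 equiv), CH2Cl2, −20 → 0 °C; aq. NaHCO3
Reagents that add atoms: none
Why: Ionic hydrogenation of a benzhydryl ether, in which BF3-assisted ionisation at C7 gives a diarylmethyl cation (stabilised by ring B and by the para methoxy group at C3) that takes hydride from Et3SiH, while the primary C8–O bond para to the acetoxy group stays intact and is released as the alcohol on work-up; the C7 stereocentre is removed here.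

Step 10
Reactants: 14 2-bromo-3-[(3-bromo-4,5-dimethoxyphenyl)methyl]-4-(hydroxymethyl)-6-methoxyphenyl acetate
Product: 16 5-hydroxyisoavrainvilleol, via benzylic bromide 15 (not isolated)
Conditions: BBr3 (8 equiv), CH2Cl2, −78 → 23 °C; H2O, 0 °C; then acetone–H2O (1:1), 23 °C, argon
Reagents that add atoms: water, O; boron tribromide, BrB(Br)Br (bromine of intermediate 15 only)
Why: BBr3 cleavage of the three aryl methyl ethers and of the aryl acetate (as acetyl bromide) frees the four phenols and turns the benzylic alcohol into bromide 15, which as a para-hydroxybenzyl bromide should be solvolysed by water through the para-quinone methide back to the CH2OH group.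

**Compound list**

1 | methyl 4-bromofuran-2-carboxylate | COC(=O)c1cc(Br)co1 | starting material
2 | methyl 4-methoxyfuran-2-carboxylate | COC(=O)c1cc(OC)co1 | intermediate
3 | (4-methoxyfuran-2-yl)methanol | COc1coc(CO)c1 | intermediate
4 | 3-bromo-4,5-dimethoxybenzaldehyde | COc1cc(C=O)cc(Br)c1OC | starting material
5 | ethynylmagnesium bromide | C#C[Mg]Br | starting material
6 | 1-(3-bromo-4,5-dimethoxyphenyl)prop-2-yn-1-ol (racemic) | COc1cc(C(O)C#C)cc(Br)c1OC | intermediate
7 | 3-bromo-1-(3-bromo-4,5-dimethoxyphenyl)prop-2-yn-1-ol (racemic) | COc1cc(C(O)C#CBr)cc(Br)c1OC | intermediate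
8 | 1-bromo-5-(1,3-dibromoprop-2-yn-1-yl)-2,3-dimethoxybenzene (racemic) | COc1cc(C(Br)C#CBr)cc(Br)c1OC | intermediate
9 | sodium (4-methoxyfuran-2-yl)methanolate (not isolated) | COc1coc(C[O-])c1.[Na+] | intermediate
10 | 2-({[3-bromo-1-(3-bromo-4,5-dimethoxyphenyl)prop-2-yn-1-yl]oxy}methyl)-4-methoxyfuran (racemic) | COc1coc(COC(C#CBr)c2cc(OC)c(OC)c(Br)c2)c1 | intermediate
11 | 6-bromo-4-(3-bromo-4,5-dimethoxyphenyl)-8-methoxy-3,10-dioxatricyclo[5.2.1.0(1,5)]deca-5,8-diene (oxanorbornadiene cycloadduct; racemic, both C7 epimers; not isolated) | COC1=CC23COC(c4cc(OC)c(OC)c(Br)c4)C2=C(Br)C1O3 | intermediate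
12 | 7-bromo-1-(3-bromo-4,5-dimethoxyphenyl)-5-methoxy-1,3-dihydroisobenzofuran-6-ol (racemic) | COc1cc2c(c(Br)c1O)C(OC2)c1cc(OC)c(OC)c(Br)c1 | intermediate
13 | 7-bromo-1-(3-bromo-4,5-dimethoxyphenyl)-5-methoxy-1,3-dihydroisobenzofuran-6-yl acetate (racemic) | COc1cc2c(c(Br)c1OC(C)=O)C(OC2)c1cc(OC)c(OC)c(Br)c1 | intermediate
14 | 2-bromo-3-[(3-bromo-4,5-dimethoxyphenyl)methyl]-4-(hydroxymethyl)-6-methoxyphenyl acetate | COc1cc(CO)c(Cc2cc(OC)c(OC)c(Br)c2)c(Br)c1OC(C)=O | intermediate
15 | 3-bromo-4-[(3-bromo-4,5-dihydroxyphenyl)methyl]-5-(bromomethyl)benzene-1,2-diol (not isolated) | Oc1cc(CBr)c(Cc2cc(O)c(O)c(Br)c2)c(Br)c1O | intermediate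
16 | 5-hydroxyisoavrainvilleol, 3-bromo-4-[(3-bromo-4,5-dihydroxyphenyl)methyl]-5-(hydroxymethyl)benzene-1,2-diol | OCc1cc(O)c(O)c(Br)c1Cc1cc(O)c(O)c(Br)c1 | target

**Count**

Total steps: 10. Longest linear sequence: 8 steps (steps 3 to 10, from aldehyde 4); the furan branch (steps 1 and 2) joins at step 6.

**Steps most likely to fail, and fallbacks**

Step 7. The cycloaddition onto the unactivated, bromine-bearing alkyne may be slower than thermal ionisation of the furfuryl benzylic ether or loss of bromine, so that decomposition overtakes ring formation. The fallback sets out from 6 and comes back at 12; it removes the bromine from the dienophile and installs it afterwards. PBr3 should convert 6 into 1-bromo-5-(1-bromoprop-2-yn-1-yl)-2,3-dimethoxybenzene F1. This alkylates the alkoxide 9 (NaH, THF, 0 °C) to give 2-({[1-(3-bromo-4,5-dimethoxyphenyl)prop-2-yn-1-yl]oxy}methyl)-4-methoxyfuran F2. Heating F2 in toluene should give, by the same cycloaddition and bridge opening on the sterically less demanding terminal alkyne, 1-(3-bromo-4,5-dimethoxyphenyl)-5-methoxy-1,3-dihydroisobenzofuran-6-ol F3. NBS with catalytic i-Pr2NH in CH2Cl2 at 0 °C should then brominate the only free position ortho to the phenol (C5) and deliver 12.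

Step 10. During demethylation and hydrolysis, the benzylic bromide or its quinone methide may alkylate the electron-rich rings of a second molecule (oligomerisation), or acetate cleavage may stay incomplete. The fallback sets out from 14 and comes back at 16; it carries C8 through the demethylation as an aldehyde. MnO2 in CH2Cl2 should oxidise the benzylic alcohol to 2-bromo-3-[(3-bromo-4,5-dimethoxyphenyl)methyl]-4-formyl-6-methoxyphenyl acetate F4. BBr3 in CH2Cl2 should then cleave the methyl ethers and the acetate without touching the formyl group, giving 3-bromo-2-[(3-bromo-4,5-dihydroxyphenyl)methyl]-4,5-dihydroxybenzaldehyde F5. NaBH4 in THF–H2O at 0 °C should reduce the aldehyde to 16.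

Step 1. Copper-catalysed C–O coupling at the furan β-position may be slow, so that protodebromination and ester saponification by carbonate compete. The fallback sets out from 1 and comes back at 2; it introduces the oxygen through boron. Miyaura borylation (bis(pinacolato)diboron, PdCl2(dppf), KOAc, dioxane, 90 °C) should give methyl 4-(4,4,5,5-tetramethyl-1,3,2-dioxaborolan-2-yl)furan-2-carboxylate F6. Oxidation with NaBO3·4H2O in THF–H2O should give methyl 4-hydroxyfuran-2-carboxylate F7 (in equilibrium with its 4-oxo-4,5-dihydro tautomer). O-methylation with Me2SO4 and K2CO3 in acetone, which restores the aromatic furan, should give 2.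

**Further compounds**

F1 | step 7 | 1-bromo-5-(1-bromoprop-2-yn-1-yl)-2,3-dimethoxybenzene (racemic) | COc1cc(C(Br)C#C)cc(Br)c1OC
F2 | step 7 | 2-({[1-(3-bromo-4,5-dimethoxyphenyl)prop-2-yn-1-yl]oxy}methyl)-4-methoxyfuran (racemic) | COc1coc(COC(C#C)c2cc(OC)c(OC)c(Br)c2)c1
F3 | step 7 | 1-(3-bromo-4,5-dimethoxyphenyl)-5-methoxy-1,3-dihydroisobenzofuran-6-ol (racemic) | COc1cc2c(cc1O)C(OC2)c1cc(OC)c(OC)c(Br)c1
F4 | step 10 | 2-bromo-3-[(3-bromo-4,5-dimethoxyphenyl)methyl]-4-formyl-6-methoxyphenyl acetate | COc1cc(C=O)c(Cc2cc(OC)c(OC)c(Br)c2)c(Br)c1OC(C)=O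
F5 | step 10 | 3-bromo-2-[(3-bromo-4,5-dihydroxyphenyl)methyl]-4,5-dihydroxybenzaldehyde | O=Cc1cc(O)c(O)c(Br)c1Cc1cc(O)c(O)c(Br)c1
F6 | step 1 | methyl 4-(4,4,5,5-tetramethyl-1,3,2-dioxaborolan-2-yl)furan-2-carboxylate | COC(=O)c1cc(B2OC(C)(C)C(C)(C)O2)co1
F7 | step 1 | methyl 4-hydroxyfuran-2-carboxylate | COC(=O)c1cc(O)co1
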